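All runs were computed for substances that don't exist, noise included.

At 5.00 d, late in its run, the birch flask reads solid substrate 0% and product 99.4%, and I hand it over to you as it stands.

- birch: solid substrate 0.10 M; enzyme 10 µM; the very flask that is asked about, followed so far
- flask: solid substrate 0.10 M; enzyme 10 µM; time 15 d

- birch (time / d: solid substrate / %, product / %): 0.625: 34.1, 43.5; 1.25: 0, 93.4; 2.08: 0.6, 100.2; 2.50: 0, 100.0; 3.00: 0, 100.5; 4.00: 0, 99.0; 5.00: 0, 99.4

(each reading ± 0.5 percentage points)

- solid, in amounts per volume of the solution: solid substrate
- the numbers in the tables scatter by 0.5 percentage points (one standard deviation)
- reactions considered so far: solid substrate <-> starting material; starting material + enzyme -> product + enzyme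
- at the start none of the solid substrate is in solution
- what has only dissolved of solid substrate counts as not reacted
- the reaction counts as stopped when no species that holds the solid substrate changes by six tenths of a point or more over the second half of the time

* the state of affairs at 15 d: stopped, and by what, or still going (for what has run out or reacted, a solid counts together with what of it has only dissolved) (it is still moving / all of the solid substrate has reacted)
* part of the solid substrate that has turned into other species by 15 d (what has only dissolved does not count)
* amount of product at 15 d, in percent of the solid substrate charged

1. I carry one number: U, the open share, the part of the charge not yet product, whether solid or dissolved. In the birch flask it reads 0.600% at 5.00 d, against a scatter of 0.5 percentage points.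

2. It read 56.5% at 0.625 d, so the birch flask has closed from there.

3. When you come at 15 d, I expect no solid substrate in the birch flask, and product at 99.4% in my own reckoning; the listed reactions hold no step out of product.

4. Add nothing to the birch flask: U already reads 0.600%, with a scatter of 0.5 points.

5. The forecast says all of the solid substrate has reacted, with conversion 100% and product 99.6%, where my figure is 99.4%: “So the mass balance closes and conversion is complete”.

The flask gives all of the solid substrate has reacted, with conversion 100% and product 100%.

    solid substrate ⇌ starting material, rate k1*(cs1 - [starting material]) while solid is left; crystals form when [starting material] > cs1 (solubility = 41.0 mM, k = 0.00310 min⁻¹)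
    starting material + enzyme → product + enzyme, rate k2*[starting material]*[enzyme]/(1 + ([starting material]/Km2) + ([starting material]/Ksi2)^2) (0.155 M, 0.0866 M, k = 340 M⁻¹ min⁻¹)

At 15.0 d this flask has U at 0%, below the last reading, and the solid substrate, its limiting reagent, stands at 0%. The same flask charged with 0.040 M of solid substrate has U at 0% at 15.0 d, with 0% of its solid substrate left and product at 100%.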